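Numbering used: butenolide ring O1, C2 (C=O), C3 (C–CH3), C4 (C–O), C5; exocyclic carbon C6; stereocentre C7.
Retrosynthetic cuts, in order: the O4–stearoyl ester bond; the ring bond O1–C5; C4–C5; C5–C6 (C5 is added as one carbon to a C6 aldehyde); and the CH2–CH2 bond between the 3-furylmethyl group and C1 of a farnesyl chain.
Forward: farnesol is oxidised at its terminal (E)-methyl group, hydrogenated there and joined to 3-furylmethyl; the chain aldehyde becomes a 1-bromoalkyne, then a 1-bromoalkenylboronate; C4 is attached as a zinc acrylate; the butenolide, the only ring made, closes last at O1–C5, before removal of the methoxymethyl (MOM) group and O-stearoylation.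
Enabling feature: O1 is bonded to C5 and lies trans to C7 across the exocyclic C5=C6 bond, while the endocyclic C3=C4 bond holds the C2 carboxyl cis to C5, so an alkenylboron at C5 meets the acid in place for a retentive C–O coupling.
Stereochemistry: C7 (S) from Ru–BINAP hydrogenation of a 2-methylallyl alcohol; (E)-C5=C6 from syn-hydroboration (B trans to C7), retentive Negishi coupling (C4 replaces Br, cis to C7) and retentive C–O coupling; the two (E)-alkenes of the chain come unchanged from (2E,6E)-farnesol.

Key step: step 16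

Assumption (step 3): the facial sense is taken from the geraniol/nerol behaviour of Ru(OAc)2(BINAP) catalysts, which predicts the (S)-alcohol from the (S)-ligand for this (E)-2-methylallyl alcohol; the (R)-ligand would be used if a first run showed the opposite sense.

Step 1
Reactants: 1 (2E,6E)-farnesol
Product: 2 (2E,6E)-farnesyl acetate
Conditions: Ac2O, pyridine, rt
Reagents that add atoms: acetic anhydride CC(=O)OC(C)=O
Why: O-acetylation of a primary allylic alcohol (nucleophilic acyl substitution) masks C1–OH so that the allylic oxidation and the hydroxyl-directed hydrogenation address only the far end of the chain.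

Step 2
Reactants: 2 (2E,6E)-farnesyl acetate
Product: 3 (2E,6E,10E)-12-hydroxy-3,7,11-trimethyldodeca-2,6,10-trien-1-yl acetate
Conditions: SeO2 (cat.), t-BuOOH, salicylic acid (cat.), CH2Cl2, 0 °C to rt
Reagents that add atoms: selenium dioxide O=[Se]=O (delivers the oxygen); tert-butyl hydroperoxide CC(C)(C)OO (terminal oxidant that restores it)
Why: Catalytic SeO2 allylic oxidation (ene reaction, then [2,3]-sigmatropic shift) attacks the (E)-methyl group of the terminal isopropylidene unit of farnesyl esters preferentially and should give the (E)-allylic alcohol; it is run to partial conversion and unreacted 2 is recycled.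

Step 3
Reactants: 3 (2E,6E,10E)-12-hydroxy-3,7,11-trimethyldodeca-2,6,10-trien-1-yl acetate
Product: 4 (2E,6E,11S)-12-hydroxy-3,7,11-trimethyldodeca-2,6-dien-1-yl acetate
Conditions: Ru(OAc)2[(S)-BINAP] (cat.), H2 (100 atm), MeOH, 20 °C
Reagents that add atoms: none
Why: Hydroxyl-directed Noyori asymmetric hydrogenation should reduce only the double bond of the free allylic alcohol (the acetate-masked and the isolated trisubstituted alkenes do not bind to ruthenium), and the BINAP ligand selects the alkene face so that C11 (C7 of the target) is set as (S).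

Step 4
Reactants: 4 (2E,6E,11S)-12-hydroxy-3,7,11-trimethyldodeca-2,6-dien-1-yl acetate
Product: 5 (2E,6E,11S)-3,7,11-trimethyldodeca-2,6-diene-1,12-diol
Conditions: K2CO3, MeOH, rt
Reagents that add atoms: none
Why: Base-catalysed transesterification (Zemplén-type methanolysis) removes the acetate without touching the stereocentre or the alkenes.

Step 5
Reactants: 5 (2E,6E,11S)-3,7,11-trimethyldodeca-2,6-diene-1,12-diol
Product: 6 (2S,6E,10E)-12-chloro-2,6,10-trimethyldodeca-6,10-dien-1-ol
Conditions: NCS, Me2S, CH2Cl2, −20 to 0 °C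
Reagents that add atoms: N-chlorosuccinimide O=C1CCC(=O)N1Cl
Why: Corey–Kim chlorination converts allylic alcohols into chlorides under neutral conditions (chloride attack on the alkoxysulfonium salt), whereas the alkoxysulfonium salt of a saturated primary alcohol returns the alcohol on work-up, so only C1 should be activated and the (E)-alkene is kept.

Step 6
Reactants: 7 3-furanmethanol
Product: 8 3-(chloromethyl)furan
Conditions: SOCl2, pyridine, Et2O, 0 °C
Reagents that add atoms: thionyl chloride O=S(Cl)Cl
Why: Chlorodehydroxylation of a primary heterobenzylic alcohol via its chlorosulfite (SN2) is standard; the volatile chloride is used at once as an ethereal solution.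

Step 7
Reactants: 8 3-(chloromethyl)furan; 6 (2S,6E,10E)-12-chloro-2,6,10-trimethyldodeca-6,10-dien-1-ol
Product: 10 (2S,6E,10E)-13-(furan-3-yl)-2,6,10-trimethyltrideca-6,10-dien-1-ol, via furan-3-ylmethylmagnesium chloride 9 (not isolated)
Conditions: Mg, THF, 0 °C; then 6 (0.4 equiv), Li2CuCl4 (cat.), THF, −10 to 0 °C
Reagents that add atoms: none
Why: Li2CuCl4-catalysed coupling of a Grignard reagent with a primary allylic chloride proceeds by SN2 substitution with retention of the (E)-alkene, as in the joining of 3-furylmethyl Grignard reagents to geranyl chloride; one equivalent of 9 is spent on the free hydroxyl, whose magnesium alkoxide is inert.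

Step 8
Reactants: 10 (2S,6E,10E)-13-(furan-3-yl)-2,6,10-trimethyltrideca-6,10-dien-1-ol
Product: 11 (2S,6E,10E)-13-(furan-3-yl)-2,6,10-trimethyltrideca-6,10-dienal
Conditions: Dess–Martin periodinane, CH2Cl2, 0 °C to rt
Reagents that add atoms: none
Why: Dess–Martin oxidation stops at the aldehyde under near-neutral conditions that should not epimerise the α-methyl stereocentre or attack the furan and alkenes; 11 is used without storage.

Step 9
Reactants: 11 (2S,6E,10E)-13-(furan-3-yl)-2,6,10-trimethyltrideca-6,10-dienal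
Product: 12 3-[(3E,7E,12S)-14,14-dibromo-4,8,12-trimethyltetradeca-3,7,13-trien-1-yl]furan
Conditions: CBr4, PPh3, Zn dust, CH2Cl2, rt; then 11, 0 °C to rt
Reagents that add atoms: carbon tetrabromide BrC(Br)(Br)Br
Why: The first stage of the Corey–Fuchs sequence (Ramirez dibromo-olefination, a Wittig-type reaction of Ph3P=CBr2) adds the future C5 and leaves α-stereocentres intact; zinc takes up the bromine so that no Ph3PBr2 meets the furan.

Step 10
Reactants: 12 3-[(3E,7E,12S)-14,14-dibromo-4,8,12-trimethyltetradeca-3,7,13-trien-1-yl]furan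
Product: 13 3-[(3E,7E,12S)-14-bromo-4,8,12-trimethyltetradeca-3,7-dien-13-yn-1-yl]furan
Conditions: NaN(SiMe3)2, THF, −78 °C
Reagents that add atoms: none
Why: E2 elimination of HBr from a 1,1-dibromoalkene with a hindered, non-nucleophilic amide stops at the 1-bromoalkyne because no halogen–metal exchange occurs, and the propargylic C7–H should not be removed at this temperature.

Step 11
Reactants: 13 3-[(3E,7E,12S)-14-bromo-4,8,12-trimethyltetradeca-3,7-dien-13-yn-1-yl]furan
Product: 16 2-[(1Z,3S,7E,11E)-1-bromo-14-(furan-3-yl)-3,7,11-trimethyltetradeca-1,7,11-trien-1-yl]-4,4,5,5-tetramethyl-1,3,2-dioxaborolane, via (Z)-1-bromoalkenyl-diisopinocampheylborane 14 (not isolated), via diethyl (Z)-1-bromoalkenylboronate 15 (not isolated)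
Conditions: (−)-Ipc2BH, THF, 0 °C to rt; CH3CHO (excess), 0 to 40 °C; pinacol, rt
Reagents that add atoms: (−)-diisopinocampheylborane, from (+)-α-pinene (boron; either antipode serves) B([C@@H]1C[C@@H]2C[C@H]([C@H]1C)C2(C)C)[C@@H]1C[C@@H]2C[C@H]([C@H]1C)C2(C)C; pinacol CC(C)(O)C(C)(C)O
Why: Syn-hydroboration of a 1-bromoalkyne by a dialkylborane places boron on the bromine-bearing carbon, so B ends trans and Br cis to C7; the hindered Ipc2BH should spare the trisubstituted alkenes and the furan (HBBr2·SMe2 would attack the alkenes and release HBr), acetaldehyde then expels both isopinocampheyl groups as α-pinene (the usual dealkylation of alkenyl-Ipc2B compounds), and pinacol transesterifies the diethyl ester.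

Step 12
Reactants: 17 ethyl 2-formylpropanoate
Product: 18 ethyl (2E)-3-(methoxymethoxy)-2-methylprop-2-enoate
Conditions: MOMCl, i-Pr2NEt, CH2Cl2, 0 °C to rt
Reagents that add atoms: chloromethyl methyl ether COCCl
Why: O-alkylation of the enol form of an α-formyl ester by the hard electrophile MOMCl gives the enol ether; the (E)-isomer (OMOM trans to the ester, β-H cis to it) is the thermodynamically preferred one and is purified by distillation.

Step 13
Reactants: 18 ethyl (2E)-3-(methoxymethoxy)-2-methylprop-2-enoate; 16 2-[(1Z,3S,7E,11E)-1-bromo-14-(furan-3-yl)-3,7,11-trimethyltetradeca-1,7,11-trien-1-yl]-4,4,5,5-tetramethyl-1,3,2-dioxaborolane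
Product: 21 ethyl (2E,4Z,6S,10E,14E)-17-(furan-3-yl)-3-(methoxymethoxy)-2,6,10,14-tetramethyl-4-(4,4,5,5-tetramethyl-1,3,2-dioxaborolan-2-yl)heptadeca-2,4,10,14-tetraenoate, via β-lithiated enol ether 19 (not isolated), via alkenylzinc chloride 20 (not isolated)
Conditions: LiN(i-Pr)2, THF, −90 °C; ZnCl2, −90 to 0 °C; then 16, Pd2(dba)3 (cat.), SPhos, THF, 25 to 50 °C
Reagents that add atoms: none
Why: β-Alkoxyacrylates are deprotonated at the vinylic β-hydrogen cis to the ester (ester-chelated α-alkoxyvinyllithium), ZnCl2 gives a configurationally stable zinc reagent, and Negishi coupling (zerovalent palladium inserts into C–Br, transmetalation and reductive elimination, all with retention) replaces Br by C4 while the pinacol boronate, which needs base to transmetalate, is spared, as known for (Z)-1-halo-1-alkenylboronates.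

Step 14
Reactants: 21 ethyl (2E,4Z,6S,10E,14E)-17-(furan-3-yl)-3-(methoxymethoxy)-2,6,10,14-tetramethyl-4-(4,4,5,5-tetramethyl-1,3,2-dioxaborolan-2-yl)heptadeca-2,4,10,14-tetraenoate
Product: 22 (2E,4Z,6S,10E,14E)-17-(furan-3-yl)-3-(methoxymethoxy)-2,6,10,14-tetramethyl-4-(4,4,5,5-tetramethyl-1,3,2-dioxaborolan-2-yl)heptadeca-2,4,10,14-tetraenoic acid
Conditions: LiOH, THF/MeOH/H2O, 40 °C; then 0.5 M HCl to pH 5, 0 °C
Reagents that add atoms: lithium hydroxide [Li+].[OH-] (its oxygen becomes the carboxyl OH)
Why: Ester saponification (BAc2) is run before fluoride exchange because MOM enol ether and alkenylboronate are base-stable, whereas an alkenyltrifluoroborate would hydrolyse in aqueous base; the brief cold acidification should spare MOM group and furan.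

Step 15
Reactants: 22 (2E,4Z,6S,10E,14E)-17-(furan-3-yl)-3-(methoxymethoxy)-2,6,10,14-tetramethyl-4-(4,4,5,5-tetramethyl-1,3,2-dioxaborolan-2-yl)heptadeca-2,4,10,14-tetraenoic acid
Product: 23 potassium trifluoroborate of (2E,4Z,6S,10E,14E)-4-borono-17-(furan-3-yl)-3-(methoxymethoxy)-2,6,10,14-tetramethylheptadeca-2,4,10,14-tetraenoic acid (BF3K on C4 of the acid chain, which is C5 of the target)
Conditions: KHF2, MeOH/H2O, rt
Reagents that add atoms: potassium hydrogen difluoride [K+].F[H-]F
Why: Fluoride exchange of a pinacol boronate with KHF2 is the standard route to potassium organotrifluoroborates, the boron form that transfers best to copper in oxidative C–O couplings.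

Step 16
Reactants: 23 potassium trifluoroborate of (2E,4Z,6S,10E,14E)-4-borono-17-(furan-3-yl)-3-(methoxymethoxy)-2,6,10,14-tetramethylheptadeca-2,4,10,14-tetraenoic acid
Product: 24 (5E)-5-[(2S,6E,10E)-13-(furan-3-yl)-2,6,10-trimethyltrideca-6,10-dien-1-ylidene]-4-(methoxymethoxy)-3-methylfuran-2(5H)-one
Conditions: CuBr (20 mol %), DMAP (40 mol %), 4 Å molecular sieves, O2 (1 atm), MeCN, 50 °C
Reagents that add atoms: none
Why: Proposed new method: the C5 alkenyl group should pass from boron to a DMAP-ligated divalent copper centre that already carries the C2 carboxylate, oxidation by O2 or by a second divalent copper should give a trivalent copper alkenyl carboxylate, and C–O reductive elimination should form O1–C5 with retention while O2 returns monovalent copper to the divalent state. The closest known reaction type is the intermolecular copper-catalysed oxidative coupling of potassium alkenyltrifluoroborates with carboxylic acids to enol esters (Chan–Lam type), which is stereospecific. The butenolide ring (O1, C2, C3, C4, C5) closes by reductive elimination from a six-membered cupracycle and not by attack on a π bond, so no enol or enolate of a C5 ketone is ever formed and the less stable (E)-geometry cannot relax. No stereocentre is created; C7 is untouched and the C5=C6 geometry is copied from 23. The step needs ring closure to outrun protodeboronation, oxidative dimerisation and intermolecular esterification; the tetrasubstituted C3=C4 bond holds CO2H and boron cis and within bonding reach, and CuBr is chosen so that no external carboxylate competes.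

Step 17
Reactants: 24 (5E)-5-[(2S,6E,10E)-13-(furan-3-yl)-2,6,10-trimethyltrideca-6,10-dien-1-ylidene]-4-(methoxymethoxy)-3-methylfuran-2(5H)-one
Product: 25 (5E)-5-[(2S,6E,10E)-13-(furan-3-yl)-2,6,10-trimethyltrideca-6,10-dien-1-ylidene]-4-hydroxy-3-methylfuran-2(5H)-one
Conditions: 1 M HCl, THF, 0 °C to rt
Reagents that add atoms: none
Why: The MOM group on a tetronate is a vinylogous acylal and should undergo acid-catalysed acetal hydrolysis under conditions too mild to hydrate the trisubstituted alkenes, open the furan or protonate C6, so the (E)-geometry and C7 are kept.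

Step 18
Reactants: 25 (5E)-5-[(2S,6E,10E)-13-(furan-3-yl)-2,6,10-trimethyltrideca-6,10-dien-1-ylidene]-4-hydroxy-3-methylfuran-2(5H)-one; 26 stearoyl chloride
Product: 27 (2E)-2-[(2S,6E,10E)-13-(furan-3-yl)-2,6,10-trimethyltrideca-6,10-dien-1-ylidene]-4-methyl-5-oxo-2,5-dihydrofuran-3-yl octadecanoate
Conditions: Et3N, CH2Cl2, 0 °C
Reagents that add atoms: none
Why: O-Acylation of the triethylammonium tetronate by the acid chloride occurs at the hard O4 oxygen (C3 is blocked by methyl) and gives the enol ester; the tetronate anion is not electrophilic, so the ylidene geometry is not at risk.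

Compound list
1 | (2E,6E)-farnesol | CC(C)=CCC/C(C)=C/CC/C(C)=C/CO | starting material
2 | (2E,6E)-farnesyl acetate | CC(C)=CCC/C(C)=C/CC/C(C)=C/COC(C)=O | intermediate
3 | (2E,6E,10E)-12-hydroxy-3,7,11-trimethyldodeca-2,6,10-trien-1-yl acetate | OC/C(C)=C/CC/C(C)=C/CC/C(C)=C/COC(C)=O | intermediate
4 | (2E,6E,11S)-12-hydroxy-3,7,11-trimethyldodeca-2,6-dien-1-yl acetate | OC[C@@H](C)CCC/C(C)=C/CC/C(C)=C/COC(C)=O | intermediate
5 | (2E,6E,11S)-3,7,11-trimethyldodeca-2,6-diene-1,12-diol | OC[C@@H](C)CCC/C(C)=C/CC/C(C)=C/CO | intermediate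
6 | (2S,6E,10E)-12-chloro-2,6,10-trimethyldodeca-6,10-dien-1-ol | OC[C@@H](C)CCC/C(C)=C/CC/C(C)=C/CCl | intermediate
7 | 3-furanmethanol | OCc1ccoc1 | starting material
8 | 3-(chloromethyl)furan | ClCc1ccoc1 | intermediate
9 | furan-3-ylmethylmagnesium chloride | Cl[Mg]Cc1ccoc1 | intermediate
10 | (2S,6E,10E)-13-(furan-3-yl)-2,6,10-trimethyltrideca-6,10-dien-1-ol | OC[C@@H](C)CCC/C(C)=C/CC/C(C)=C/CCc1ccoc1 | intermediate
11 | (2S,6E,10E)-13-(furan-3-yl)-2,6,10-trimethyltrideca-6,10-dienal | O=C[C@@H](C)CCC/C(C)=C/CC/C(C)=C/CCc1ccoc1 | intermediate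
12 | 3-[(3E,7E,12S)-14,14-dibromo-4,8,12-trimethyltetradeca-3,7,13-trien-1-yl]furan | BrC(Br)=C[C@@H](C)CCC/C(C)=C/CC/C(C)=C/CCc1ccoc1 | intermediate
13 | 3-[(3E,7E,12S)-14-bromo-4,8,12-trimethyltetradeca-3,7-dien-13-yn-1-yl]furan | BrC#C[C@@H](C)CCC/C(C)=C/CC/C(C)=C/CCc1ccoc1 | intermediate
14 | [(1Z,3S,7E,11E)-1-bromo-14-(furan-3-yl)-3,7,11-trimethyltetradeca-1,7,11-trien-1-yl]bis(isopinocampheyl)borane | B(/C(Br)=C/[C@@H](C)CCC/C(C)=C/CC/C(C)=C/CCc1ccoc1)([C@@H]1C[C@@H]2C[C@H]([C@H]1C)C2(C)C)[C@@H]1C[C@@H]2C[C@H]([C@H]1C)C2(C)C | intermediate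
15 | diethyl [(1Z,3S,7E,11E)-1-bromo-14-(furan-3-yl)-3,7,11-trimethyltetradeca-1,7,11-trien-1-yl]boronate | CCOB(OCC)/C(Br)=C/[C@@H](C)CCC/C(C)=C/CC/C(C)=C/CCc1ccoc1 | intermediate
16 | 2-[(1Z,3S,7E,11E)-1-bromo-14-(furan-3-yl)-3,7,11-trimethyltetradeca-1,7,11-trien-1-yl]-4,4,5,5-tetramethyl-1,3,2-dioxaborolane | CC1(C)OB(OC1(C)C)/C(Br)=C/[C@@H](C)CCC/C(C)=C/CC/C(C)=C/CCc1ccoc1 | intermediate
17 | ethyl 2-formylpropanoate | CCOC(=O)C(C)C=O | starting material
18 | ethyl (2E)-3-(methoxymethoxy)-2-methylprop-2-enoate | CCOC(=O)/C(C)=C/OCOC | intermediate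
19 | ethyl (2E)-3-lithio-3-(methoxymethoxy)-2-methylprop-2-enoate (Li cis to the ester) | CCOC(=O)/C(C)=C(\[Li])OCOC | intermediate
20 | [(1Z)-3-ethoxy-1-(methoxymethoxy)-2-methyl-3-oxoprop-1-en-1-yl]zinc chloride (Zn cis to the ester) | CCOC(=O)/C(C)=C(\[Zn]Cl)OCOC | intermediate
21 | ethyl (2E,4Z,6S,10E,14E)-17-(furan-3-yl)-3-(methoxymethoxy)-2,6,10,14-tetramethyl-4-(4,4,5,5-tetramethyl-1,3,2-dioxaborolan-2-yl)heptadeca-2,4,10,14-tetraenoate | CCOC(=O)/C(C)=C(\C(=C/[C@@H](C)CCC/C(C)=C/CC/C(C)=C/CCc1ccoc1)B1OC(C)(C)C(C)(C)O1)OCOC | intermediate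
22 | (2E,4Z,6S,10E,14E)-17-(furan-3-yl)-3-(methoxymethoxy)-2,6,10,14-tetramethyl-4-(4,4,5,5-tetramethyl-1,3,2-dioxaborolan-2-yl)heptadeca-2,4,10,14-tetraenoic acid | OC(=O)/C(C)=C(\C(=C/[C@@H](C)CCC/C(C)=C/CC/C(C)=C/CCc1ccoc1)B1OC(C)(C)C(C)(C)O1)OCOC | intermediate
23 | potassium trifluoroborate of (2E,4Z,6S,10E,14E)-4-borono-17-(furan-3-yl)-3-(methoxymethoxy)-2,6,10,14-tetramethylheptadeca-2,4,10,14-tetraenoic acid | OC(=O)/C(C)=C(\C(=C/[C@@H](C)CCC/C(C)=C/CC/C(C)=C/CCc1ccoc1)[B-](F)(F)F)OCOC.[K+] | intermediate
24 | (5E)-5-[(2S,6E,10E)-13-(furan-3-yl)-2,6,10-trimethyltrideca-6,10-dien-1-ylidene]-4-(methoxymethoxy)-3-methylfuran-2(5H)-one | COCOC1=C(C)C(=O)O/C1=C/[C@@H](C)CCC/C(C)=C/CC/C(C)=C/CCc1ccoc1 | intermediate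
25 | (5E)-5-[(2S,6E,10E)-13-(furan-3-yl)-2,6,10-trimethyltrideca-6,10-dien-1-ylidene]-4-hydroxy-3-methylfuran-2(5H)-one | OC1=C(C)C(=O)O/C1=C/[C@@H](C)CCC/C(C)=C/CC/C(C)=C/CCc1ccoc1 | intermediate
26 | stearoyl chloride | CCCCCCCCCCCCCCCCCC(Cl)=O | starting material
27 | (2E)-2-[(2S,6E,10E)-13-(furan-3-yl)-2,6,10-trimethyltrideca-6,10-dien-1-ylidene]-4-methyl-5-oxo-2,5-dihydrofuran-3-yl octadecanoate | CCCCCCCCCCCCCCCCCC(=O)OC1=C(C)C(=O)O/C1=C/[C@@H](C)CCC/C(C)=C/CC/C(C)=C/CCc1ccoc1 | target

Total step count: 18. Longest linear sequence: 16 steps from farnesol (steps 1–5, 7–11, 13–18); steps 6 and 12 prepare the two side components.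

Steps most likely to fail

Step 16. Transfer of the crowded, fully substituted C5 alkenyl group from boron to copper may be slower than protodeboronation or oxidative dimerisation, or the copper intermediate may form ester oligomers between molecules instead of closing the ring. The fallback sets out from 23 and comes back at 24. Ipso-iododeboronation of 23 with NaI and TsN(Cl)Na in aqueous THF at 0 °C, a substitution that keeps alkene geometry, would give (2E,4E,6S,10E,14E)-17-(furan-3-yl)-4-iodo-3-(methoxymethoxy)-2,6,10,14-tetramethylheptadeca-2,4,10,14-tetraenoic acid F1; one equivalent of the iodinating agent is used so that the fast substitution at boron outruns attack on the furan. Copper iodide (CuI) with trans-N,N'-dimethylcyclohexane-1,2-diamine and Cs2CO3 in toluene at 60–80 °C would then close the ring to 24 by Ullmann-type intramolecular O-vinylation of the carboxylate, a known route to enol lactones that also keeps the alkene geometry.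

Step 13. Oxidative addition at the hindered bromide and transmetalation of an ester-chelated, weakly nucleophilic alkenylzinc may be slow; the zinc reagent could then add to boron (1,2-migration with inversion at C5, giving the wrong geometry) or decompose. The fallback sets out from 18 and 16 and comes back at 21. The lithiated enol ether 19, made as in step 13, would be quenched with Bu3SnCl at −90 °C to give the isolable ethyl (2Z)-3-(methoxymethoxy)-2-methyl-3-(tributylstannyl)prop-2-enoate F2. This α-alkoxyalkenylstannane, which cannot attack boron, would be joined to 16 by a copper-assisted Stille coupling (Pd(PPh3)4, copper thiophene-2-carboxylate Cu(O2CC4H3S), NMP, rt to 50 °C, no base or fluoride, so the boronate stays silent) to give 21 with retention at both partners.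

Step 3. Facial discrimination may be insufficient for a 2-methyl-substituted allylic alcohol, and allylic isomerisation to the aldehyde may compete. The fallback sets out from 3 and comes back at 5. Oxidation of 3 with MnO2 in CH2Cl2 would give (2E,6E,10E)-3,7,11-trimethyl-12-oxododeca-2,6,10-trien-1-yl acetate F3, and Pinnick oxidation (NaClO2, NaH2PO4, 2-methyl-2-butene, t-BuOH/H2O) would give (2E,6E,10E)-12-acetoxy-2,6,10-trimethyldodeca-2,6,10-trienoic acid F4. Carboxylate-directed hydrogenation of this (E)-2-methyl-2-enoic acid, the tiglic acid class for which Ru–BINAP-type catalysts are well established, would use Ru(OAc)2(H8-BINAP) in the antipode that converts tiglic acid into (S)-2-methylbutanoic acid (expected to be the (S)-ligand). It should give (2S,6E,10E)-12-acetoxy-2,6,10-trimethyldodeca-6,10-dienoic acid F5. LiAlH4 in THF at 0 °C would reduce the acid and cleave the acetate in one operation to the diol 5.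

Further compounds
F1 | step 16 | (2E,4E,6S,10E,14E)-17-(furan-3-yl)-4-iodo-3-(methoxymethoxy)-2,6,10,14-tetramethylheptadeca-2,4,10,14-tetraenoic acid | OC(=O)/C(C)=C(\C(I)=C/[C@@H](C)CCC/C(C)=C/CC/C(C)=C/CCc1ccoc1)OCOC
F2 | step 13 | ethyl (2Z)-3-(methoxymethoxy)-2-methyl-3-(tributylstannyl)prop-2-enoate | CCOC(=O)/C(C)=C(\[Sn](CCCC)(CCCC)CCCC)OCOC
F3 | step 3 | (2E,6E,10E)-3,7,11-trimethyl-12-oxododeca-2,6,10-trien-1-yl acetate | O=C/C(C)=C/CC/C(C)=C/CC/C(C)=C/COC(C)=O
F4 | step 3 | (2E,6E,10E)-12-acetoxy-2,6,10-trimethyldodeca-2,6,10-trienoic acid | OC(=O)/C(C)=C/CC/C(C)=C/CC/C(C)=C/COC(C)=O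
F5 | step 3 | (2S,6E,10E)-12-acetoxy-2,6,10-trimethyldodeca-6,10-dienoic acid | OC(=O)[C@@H](C)CCC/C(C)=C/CC/C(C)=C/COC(C)=O
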